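**Plan**

- Retrosynthesis: the C8–CH(Ph) bond is cut first (Friedel–Crafts cut) to (S)-strobopinin 10 and the benzhydrol 16 of the methoxy-methyl-resorcinol ring, blocked with Br at its one free position. The C3–C4 bond of ring C of 10 is cut next, to aldehyde 8 with an ortho 1-phenylvinyl ether. The O1–C2 bond and the ring A formyl and hydroxyl groups then go back to 2-methylresorcinol.
- Enabling feature: in ring C the array O1–C2H(Ph)–C3H2–C4(=O) sits on the ortho pair C8a/C4a of ring A, C2 is β to the ketone and C3 is an unsubstituted CH2. Ring C is therefore the formal adduct of the aldehyde C4–H across the enol ether O1–C2(Ph)=C3H2.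
- Forward: ring A is dressed by symmetry (C6 methyl para to the future O1), the vinyl ether is installed, ring C is closed by enantioselective rhodium-catalysed hydroacylation and the MOM groups are removed. The two aryl halves are then joined at C8 and the bromine is taken off.
- Stereochemistry: C2 (S) comes from the chiral bisphosphine on rhodium in the ring closure. The triarylmethine (S) comes from a chiral phosphoric acid in the arylation of an ortho-quinone methide.

Key step: step 6

Assumption: the enantiomers of DTBM-SEGPHOS in step 6 and TRIP in step 12 that give the (S) centres can be chosen by a test run; both antipodes of each are commercial.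

**Route**

Step 1
Reactants: 1 2-methylresorcinol (2-methylbenzene-1,3-diol)
Product: 2 1,3-bis(methoxymethoxy)-2-methylbenzene
Conditions: NaH (2.4 equiv), MOMCl (2.4 equiv), DMF, 0 °C to rt
Reagents that add atoms: chloromethyl methyl ether (MOMCl), COCCl
Why: Williamson-type O-alkylation of both phenoxides with the reactive α-chloro ether should give the bis-acetal, which masks the future 5-OH and 7-OH and adds no aromatic C–H that could interfere in step 2.

Step 2
Reactants: 2 1,3-bis(methoxymethoxy)-2-methylbenzene
Product: 4 3,5-bis(methoxymethoxy)-4-methylphenol, via pinacol arylboronate 3 (not isolated)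
Conditions: [Ir(cod)OMe]2 (1.5 mol %), 4,4'-di-tert-butyl-2,2'-bipyridine (3 mol %), B2pin2 (0.7 equiv), THF, 80 °C; then aq H2O2, NaOH, 0 °C to rt, same flask
Reagents that add atoms: bis(pinacolato)diboron, CC1(C)OB(OC1(C)C)B1OC(C)(C)C(C)(C)O1 (boron of 3); hydrogen peroxide, OO (phenol oxygen of 4)
Why: Sterically governed iridium-catalysed C–H borylation (Hartwig–Miyaura type) should go only to the one ring C–H without an ortho substituent, which lies para to the methyl group (the future C8a–O1), and the boronate is oxidised in place to the phenol.

Step 3
Reactants: 4 3,5-bis(methoxymethoxy)-4-methylphenol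
Product: 5 6-hydroxy-2,4-bis(methoxymethoxy)-3-methylbenzaldehyde
Conditions: MgCl2 (1.5 equiv), Et3N (3.8 equiv), paraformaldehyde (6 equiv), MeCN, reflux
Reagents that add atoms: paraformaldehyde (as formaldehyde), C=O
Why: Magnesium-phenoxide-directed ortho-formylation (Casnati–Skattebøl) places the formyl group only ortho to the free hydroxyl, and the two ortho positions of 4 are equivalent by symmetry, so a single aldehyde with CHO between OH and OMOM is expected.

Step 4
Reactants: 5 6-hydroxy-2,4-bis(methoxymethoxy)-3-methylbenzaldehyde; 6 rac-2-bromo-1-phenylethanol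
Product: 7 rac-6-(2-bromo-1-phenylethoxy)-2,4-bis(methoxymethoxy)-3-methylbenzaldehyde
Conditions: PPh3 (1.5 equiv), DIAD (1.5 equiv), THF, 0 °C to rt
Reagents that add atoms: none
Why: Mitsunobu etherification suits the acidic salicylaldehyde-type hydroxyl of 5, and the β-bromine suppresses ionisation of the benzylic oxyphosphonium so that SN2 displacement is expected; the new centre is racemic and is erased in step 5.

Step 5
Reactants: 7 rac-6-(2-bromo-1-phenylethoxy)-2,4-bis(methoxymethoxy)-3-methylbenzaldehyde
Product: 8 2,4-bis(methoxymethoxy)-3-methyl-6-[(1-phenylethenyl)oxy]benzaldehyde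
Conditions: KOtBu (1.3 equiv), THF, −20 °C to rt
Reagents that add atoms: none
Why: E2 dehydrobromination can only remove the benzylic, oxygen-bearing hydrogen, so the α-aryloxystyrene is the sole alkene possible, and the aldehyde has no α-hydrogen for the base to enolise.

Step 6
Reactants: 8 2,4-bis(methoxymethoxy)-3-methyl-6-[(1-phenylethenyl)oxy]benzaldehyde
Product: 9 (2S)-5,7-bis(methoxymethoxy)-6-methyl-2-phenyl-2,3-dihydro-4H-chromen-4-one
Conditions: [Rh(cod)Cl]2 (2.5 mol %), DTBM-SEGPHOS (5.5 mol %, of the sense that gives the (2S) product), NaB[3,5-(CF3)2C6H3]4 (5 mol %), degassed 1,4-dioxane, 60–80 °C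
Reagents that add atoms: none
Why: Proposed new method: the cationic monovalent rhodium bisphosphine should add oxidatively into the aldehyde C–H bond of 8, helped by the neighbouring enol-ether oxygen and alkene, to give a trivalent acyl rhodium hydride, which delivers hydride to the inner alkene carbon (the future C2) and then forms the C3–C4 bond by reductive elimination from a seven-membered acyl alkyl rhodacycle. The closest known reaction type is the rhodium-bisphosphine-catalysed enantioselective intramolecular hydroacylation of 1,1-disubstituted alkenes held ortho to an aryl aldehyde (2-vinyl- and 2-allylbenzaldehydes, N-vinyl heteroaryl aldehydes), which gives benzo-fused ketones with a β-stereocentre; an oxygen-linked 1-arylvinyl ether closing to a flavanone has not been shown. Ring C closes in the 6-endo-trig mode, both alkene carbons becoming ring atoms. The C2 stereocentre is set in the hydride insertion, where the chiral pocket of the bisphosphine selects the alkene face (catalyst control, 8 being achiral). The step needs endo over exo insertion and ring closure over decarbonylation: the exo path would put rhodium on the fully substituted carbon and require reductive elimination to a quaternary centre, the alkene has no allylic hydrogen and cannot isomerise, and the short rigid ortho tether keeps the alkene at the metal so that insertion should outrun CO loss. The neutral conditions spare the base-labile C2 centre, and the MOM ethers keep a phenoxide from binding rhodium on the side away from the alkene.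

Step 7
Reactants: 9 (2S)-5,7-bis(methoxymethoxy)-6-methyl-2-phenyl-2,3-dihydro-4H-chromen-4-one
Product: 10 (2S)-5,7-dihydroxy-6-methyl-2-phenyl-2,3-dihydro-4H-chromen-4-one ((S)-strobopinin)
Conditions: 3 M aq HCl, MeOH, 45 °C
Reagents that add atoms: none
Why: Acid-catalysed acetal exchange with methanol should remove both MOM groups, and acid is chosen because the flavanone C2 centre is lost through base-induced ring opening to the chalcone but should hold under mild acid.

Step 8
Reactants: 11 2,4,6-trihydroxytoluene (2-methylbenzene-1,3,5-triol)
Product: 13 2,4,6-trihydroxy-3-methylbenzaldehyde, via aryl iminium chloride 12 (not isolated)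
Conditions: POCl3 (1.1 equiv), DMF (1.2 equiv), EtOAc, 0 °C to rt; then H2O, 50 °C
Reagents that add atoms: N,N-dimethylformamide, CN(C)C=O (formyl carbon); water, O (formyl oxygen)
Why: Vilsmeier–Haack formylation of the very nucleophilic phloroglucinol ring should stop after one substitution because the iminium group deactivates the ring, and the two free positions of 11 are equivalent, so only one aldehyde can form.

Step 9
Reactants: 13 2,4,6-trihydroxy-3-methylbenzaldehyde
Product: 14 2,6-dihydroxy-4-methoxy-3-methylbenzaldehyde
Conditions: Me2SO4 (1.0 equiv), K2CO3 (1.1 equiv), acetone, 0 °C to rt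
Reagents that add atoms: dimethyl sulfate, COS(=O)(=O)OC
Why: Chemoselective Williamson O-methylation is expected at the 4-hydroxyl, which is para to the formyl group and hence the most acidic and not held in the hydrogen bond to the carbonyl, and the hard sulfate electrophile favours O- over C-methylation.

Step 10
Reactants: 14 2,6-dihydroxy-4-methoxy-3-methylbenzaldehyde
Product: 15 3-bromo-2,6-dihydroxy-4-methoxy-5-methylbenzaldehyde
Conditions: NBS (1.0 equiv), MeCN, 0 °C, dark
Reagents that add atoms: N-bromosuccinimide, O=C1CCC(=O)N1Br
Why: Electrophilic aromatic bromination can only occur at the single free ring position, and the bromine is a temporary block that stops this ring from acting as a nucleophile in step 12.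

Step 11
Reactants: 15 3-bromo-2,6-dihydroxy-4-methoxy-5-methylbenzaldehyde
Product: 16 rac-(3-bromo-2,6-dihydroxy-4-methoxy-5-methylphenyl)(phenyl)methanol
Conditions: PhMgBr (3.5 equiv), THF, −20 to 0 °C; aq NH4Cl; used crude
Reagents that add atoms: phenylmagnesium bromide, Br[Mg]c1ccccc1
Why: Grignard addition to the aldehyde should follow deprotonation of the two phenols by the first two equivalents, the aryl bromide being inert to PhMgBr at this temperature; the carbinol centre is racemic and becomes planar in step 12.

Step 12
Reactants: 10 (S)-strobopinin; 16 rac-(3-bromo-2,6-dihydroxy-4-methoxy-5-methylphenyl)(phenyl)methanol (1.3 equiv, added slowly)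
Product: 18 (2S)-8-[(S)-(3-bromo-2,6-dihydroxy-4-methoxy-5-methylphenyl)(phenyl)methyl]-5,7-dihydroxy-6-methyl-2-phenyl-2,3-dihydro-4H-chromen-4-one, via ortho-quinone methide 17 (not isolated)
Conditions: TRIP (10 mol %, the enantiomer that delivers the (S) triarylmethine), CH2Cl2 (toluene as co-solvent), 5 Å MS, −20 to 0 °C
Reagents that add atoms: none
Why: Chiral-phosphoric-acid-catalysed dehydration of an ortho-hydroxybenzhydrol to its ortho-quinone methide followed by enantioselective Friedel–Crafts 1,4-addition of a phenol is a known way to triarylmethanes; here C8 is the only unsubstituted, phenol-activated position of 10, the 7-OH hydrogen-bonds to the phosphate so that the acid holds both partners and fixes which face of the benzylidene carbon is attacked (catalyst control of the new (S) centre, C2 being remote), and the fully substituted ring of 16 cannot compete as a nucleophile.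

Step 13
Reactants: 18 (2S)-8-[(S)-(3-bromo-2,6-dihydroxy-4-methoxy-5-methylphenyl)(phenyl)methyl]-5,7-dihydroxy-6-methyl-2-phenyl-2,3-dihydro-4H-chromen-4-one
Product: 19 (2S)-8-[(S)-(2,6-dihydroxy-4-methoxy-3-methylphenyl)(phenyl)methyl]-5,7-dihydroxy-6-methyl-2-phenyl-2,3-dihydro-4H-chromen-4-one (target)
Conditions: H2 (1 atm), 10% Pd/C, NaOAc (1.5 equiv), EtOAc/MeOH, rt
Reagents that add atoms: none
Why: Palladium-catalysed hydrogenolysis of the aryl C–Br bond should be fast under conditions that leave the chelated aryl ketone, the cyclic benzylic ether and both stereocentres alone, with acetate taking up the HBr without opening ring C.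

**Compound list**

1 | 2-methylresorcinol | Cc1c(O)cccc1O | starting material
2 | 1,3-bis(methoxymethoxy)-2-methylbenzene | COCOc1cccc(OCOC)c1C | intermediate
3 | 2-[3,5-bis(methoxymethoxy)-4-methylphenyl]-4,4,5,5-tetramethyl-1,3,2-dioxaborolane | COCOc1cc(B2OC(C)(C)C(C)(C)O2)cc(OCOC)c1C | intermediate
4 | 3,5-bis(methoxymethoxy)-4-methylphenol | COCOc1cc(O)cc(OCOC)c1C | intermediate
5 | 6-hydroxy-2,4-bis(methoxymethoxy)-3-methylbenzaldehyde | COCOc1cc(O)c(C=O)c(OCOC)c1C | intermediate
6 | rac-2-bromo-1-phenylethanol | OC(CBr)c1ccccc1 | starting material
7 | rac-6-(2-bromo-1-phenylethoxy)-2,4-bis(methoxymethoxy)-3-methylbenzaldehyde | COCOc1cc(OC(CBr)c2ccccc2)c(C=O)c(OCOC)c1C | intermediate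
8 | 2,4-bis(methoxymethoxy)-3-methyl-6-[(1-phenylethenyl)oxy]benzaldehyde | COCOc1cc(OC(=C)c2ccccc2)c(C=O)c(OCOC)c1C | intermediate
9 | (2S)-5,7-bis(methoxymethoxy)-6-methyl-2-phenyl-2,3-dihydro-4H-chromen-4-one | COCOc1cc2O[C@H](c3ccccc3)CC(=O)c2c(OCOC)c1C | intermediate
10 | (2S)-5,7-dihydroxy-6-methyl-2-phenyl-2,3-dihydro-4H-chromen-4-one ((S)-strobopinin) | Cc1c(O)cc2O[C@H](c3ccccc3)CC(=O)c2c1O | intermediate
11 | 2,4,6-trihydroxytoluene | Cc1c(O)cc(O)cc1O | starting material
12 | [(2,4,6-trihydroxy-3-methylphenyl)methylidene]dimethylammonium chloride | Cc1c(O)cc(O)c(C=[N+](C)C)c1O.[Cl-] | intermediate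
13 | 2,4,6-trihydroxy-3-methylbenzaldehyde | Cc1c(O)cc(O)c(C=O)c1O | intermediate
14 | 2,6-dihydroxy-4-methoxy-3-methylbenzaldehyde | COc1cc(O)c(C=O)c(O)c1C | intermediate
15 | 3-bromo-2,6-dihydroxy-4-methoxy-5-methylbenzaldehyde | COc1c(Br)c(O)c(C=O)c(O)c1C | intermediate
16 | rac-(3-bromo-2,6-dihydroxy-4-methoxy-5-methylphenyl)(phenyl)methanol | COc1c(Br)c(O)c(C(O)c2ccccc2)c(O)c1C | intermediate
17 | 6-benzylidene-4-bromo-5-hydroxy-3-methoxy-2-methylcyclohexa-2,4-dien-1-one | COC1=C(C)C(=O)C(=Cc2ccccc2)C(O)=C1Br | intermediate
18 | (2S)-8-[(S)-(3-bromo-2,6-dihydroxy-4-methoxy-5-methylphenyl)(phenyl)methyl]-5,7-dihydroxy-6-methyl-2-phenyl-2,3-dihydro-4H-chromen-4-one | COc1c(Br)c(O)c([C@H](c2ccccc2)c2c(O)c(C)c(O)c3c2O[C@H](c2ccccc2)CC3=O)c(O)c1C | intermediate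
19 | (2S)-8-[(S)-(2,6-dihydroxy-4-methoxy-3-methylphenyl)(phenyl)methyl]-5,7-dihydroxy-6-methyl-2-phenyl-2,3-dihydro-4H-chromen-4-one | COc1cc(O)c([C@H](c2ccccc2)c2c(O)c(C)c(O)c3c2O[C@H](c2ccccc2)CC3=O)c(O)c1C | target

**Step count and risks**

Total steps: 13. Longest linear sequence: 9 (steps 1–7, 12, 13); steps 8–11 make the second fragment.

Steps most likely to fail:

1. Step 6 (proposed new method). The acyl rhodium hydride of this doubly ortho-substituted aldehyde may lose CO, the alkene may insert in the exo sense, or the hydride transfer may discriminate poorly between the alkene faces. The fallback uses known chemistry and takes the C2 centre from the chiral pool. It sets out from 5. Mitsunobu etherification with commercial (S)-2-bromo-1-phenylethanol (O[C@H](CBr)c1ccccc1; PPh3, DIAD, THF) should give, with inversion, (R)-6-(2-bromo-1-phenylethoxy)-2,4-bis(methoxymethoxy)-3-methylbenzaldehyde F1. An N-heterocyclic carbene generated from 3-benzyl-5-(2-hydroxyethyl)-4-methylthiazolium chloride with DBU (toluene, 60 °C) then turns the aldehyde into its Breslow intermediate, which displaces the primary bromide intramolecularly. This forms the same C3–C4 bond with C2 already in place and comes back to the route at 9. The base is kept weak and sub-stoichiometric in free form to limit elimination of HBr and opening of ring C.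

2. Step 12. Facial selectivity at the benzylidene carbon may be poor, because the quinone methide carries two flanking oxygen groups, or the arylation may be reversible under acid and erode the ratio. The fallback replaces catalyst control by separation of diastereomers. It sets out from 10 and 16: the same arylation is run with achiral diphenyl phosphate (CH2Cl2, 0 °C), which should give 18 together with its methine epimer (2S)-8-[(R)-(3-bromo-2,6-dihydroxy-4-methoxy-5-methylphenyl)(phenyl)methyl]-5,7-dihydroxy-6-methyl-2-phenyl-2,3-dihydro-4H-chromen-4-one F2. Because C2 is fixed, the two are diastereomers and are separated by preparative chromatography. The route is rejoined at 18.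

3. Step 9. Methylation may occur at more than one hydroxyl, at an ortho hydroxyl, or at the free ring carbon. The fallback replaces selection by acidity with selection by chelation. It sets out from 13: exhaustive O-methylation (excess Me2SO4, K2CO3, acetone, reflux) should give 2,4,6-trimethoxy-3-methylbenzaldehyde F3. BCl3 (CH2Cl2, 0 °C to rt) should then cleave only the two methoxy groups ortho to the formyl group through boron chelation to the carbonyl. This comes back to the route at 14.

Further compounds
F1 | step 6 | (R)-6-(2-bromo-1-phenylethoxy)-2,4-bis(methoxymethoxy)-3-methylbenzaldehyde | COCOc1cc(O[C@@H](CBr)c2ccccc2)c(C=O)c(OCOC)c1C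
F2 | step 12 | (2S)-8-[(R)-(3-bromo-2,6-dihydroxy-4-methoxy-5-methylphenyl)(phenyl)methyl]-5,7-dihydroxy-6-methyl-2-phenyl-2,3-dihydro-4H-chromen-4-one | COc1c(Br)c(O)c([C@@H](c2ccccc2)c2c(O)c(C)c(O)c3c2O[C@H](c2ccccc2)CC3=O)c(O)c1C
F3 | step 9 | 2,4,6-trimethoxy-3-methylbenzaldehyde | COc1cc(OC)c(C=O)c(OC)c1C
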